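**Retrosynthetic overview**
1. Feature: ring A (4-hydroxy-3-methoxyphenyl) carries the benzylic CH2 bound to lactone C3 on its C1, OMe on C3 and OH on C4. This matches a 4-alkyl-2-methoxycyclohex-2-enone (alkyl on C4, OMe on C2, carbonyl at C1), which lies one dehydrogenation below the phenol.
2. Target 21 is traced back to enone 19 by undoing the aromaticity of ring A, so the phenol is never protected and ring A is never substituted as an arene.
3. Enone 19 is cut at C4–C5 and C2=C3 of the carbocycle into lactone propanal 12 (supplies C3 and C4) and 1-methoxybut-3-en-2-one 16 (supplies C5, C6, C1 and C2). The forward sense is Michael addition followed by aldol condensation.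
4. Aldehyde 12 comes from (R)-lactone 7 by trans allylation, hydroboration–oxidation and alcohol oxidation. Lactone 7 comes from 1 and 2 by Stobbe condensation, asymmetric hydrogenation and ester-selective reduction, and 16 comes from acid chloride 13 via its Weinreb amide.
5. Order of rings: ring C (trimethoxyphenyl) is bought, lactone ring B closes in step 3, and the carbocycle closes in step 9 and becomes aromatic ring A in step 10.

Key step: step 9

Assumption: the (S,S) antipode of Et-DuPHOS is taken to deliver (R)-acid 5, by analogy with the chelate model for β-substituted itaconate half-esters. The sense is to be checked on lactone 7, and the (R,R) ligand would be used if it proves opposite.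

Step 1
Reactants: 1 3,4,5-trimethoxybenzaldehyde; 2 dimethyl succinate
Product: 4 (E)-3-(methoxycarbonyl)-4-(3,4,5-trimethoxyphenyl)but-3-enoic acid, via paraconic lactone 3 (not isolated)
Conditions: NaOMe (1.5 equiv), MeOH, reflux; then aq HCl
Reagents that add atoms: none
Why: Stobbe condensation, in which the succinate enolate adds to the aldehyde, the alkoxide closes to lactone 3 with loss of methoxide, and irreversible E1cB opening gives the carboxylate of the (E)-half-ester with the free acid on the CH2 arm and the ester on the alkene carbon.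

Step 2
Reactants: 4 (E)-3-(methoxycarbonyl)-4-(3,4,5-trimethoxyphenyl)but-3-enoic acid
Product: 5 (R)-3-(methoxycarbonyl)-4-(3,4,5-trimethoxyphenyl)butanoic acid
Conditions: H2 (5 bar), [Rh(cod)((S,S)-Et-DuPHOS)]BF4 (0.5 mol %), NaOMe (10 mol %), MeOH, rt
Reagents that add atoms: none
Why: Rhodium-catalysed asymmetric hydrogenation of a Stobbe-type itaconate half-ester, in which carboxylate and alkene bind the cationic rhodium centre as a chelate, so the C2-symmetric bisphospholane decides which alkene face receives H2 and sets the carbon that becomes lactone C4 as (R).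

Step 3
Reactants: 5 (R)-3-(methoxycarbonyl)-4-(3,4,5-trimethoxyphenyl)butanoic acid
Product: 7 (R)-4-(3,4,5-trimethoxybenzyl)dihydrofuran-2(3H)-one, via hydroxy acid 6 (not isolated)
Conditions: KOH (1.0 equiv), EtOH, 0 °C; CaCl2, NaBH4, EtOH, −10 °C to rt; then 3 M HCl, rt
Reagents that add atoms: none
Why: Chemoselective ester reduction with Ca(BH4)2 made in the flask, in which the potassium carboxylate is inert while the methyl ester goes to the primary alcohol, and acidification closes hydroxy acid 6 to the γ-lactone (ring B, 5-exo-trig lactonisation) without touching the stereocentre.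

Step 4
Reactants: 7 (R)-4-(3,4,5-trimethoxybenzyl)dihydrofuran-2(3H)-one
Product: 9 (3R,4R)-3-allyl-4-(3,4,5-trimethoxybenzyl)dihydrofuran-2(3H)-one, via lithium enolate 8 (not isolated)
Conditions: LiN(SiMe3)2 (1.05 equiv), THF, −78 °C; allyl bromide (1.2 equiv), −78 to −30 °C
Reagents that add atoms: allyl bromide, C=CCBr; LiN(SiMe3)2, [Li+].C[Si](C)(C)[N-][Si](C)(C)C (lithium stays only in 8)
Why: Diastereoselective lactone enolate alkylation, in which allyl bromide approaches enolate 8 on the face opposite the C4 benzyl group and sets C3 as (R) in the trans arrangement that is also the thermodynamic one.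

Step 5
Reactants: 9 (3R,4R)-3-allyl-4-(3,4,5-trimethoxybenzyl)dihydrofuran-2(3H)-one
Product: 11 (3R,4R)-3-(3-hydroxypropyl)-4-(3,4,5-trimethoxybenzyl)dihydrofuran-2(3H)-one, via B-alkyl borane 10 (not isolated)
Conditions: 9-BBN-H (1.3 equiv), THF, 0 °C to rt; then 30 % H2O2, 3 M aq NaOAc, 0 °C to rt
Reagents that add atoms: hydrogen peroxide, OO; 9-borabicyclo[3.3.1]nonane, C1CC2CCCC(C1)B2 (its boron and carbons stay only in 10)
Why: Anti-Markovnikov hydroboration–oxidation, in which 9-BBN-H adds to the terminal alkene far faster than it reduces a lactone, and the acetate-buffered peroxide oxidises the C–B bond without opening ring B or touching either stereocentre.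

Step 6
Reactants: 11 (3R,4R)-3-(3-hydroxypropyl)-4-(3,4,5-trimethoxybenzyl)dihydrofuran-2(3H)-one
Product: 12 3-[(3R,4R)-2-oxo-4-(3,4,5-trimethoxybenzyl)tetrahydrofuran-3-yl]propanal
Conditions: Dess–Martin periodinane (1.2 equiv), CH2Cl2, 0 °C to rt
Reagents that add atoms: none
Why: Dess–Martin oxidation stops at the aldehyde under neutral, water-free conditions that leave the lactone, its α-stereocentre and the electron-rich arene alone.

Step 7
Reactants: 13 methoxyacetyl chloride
Product: 14 N,2-dimethoxy-N-methylacetamide
Conditions: MeNH(OMe)·HCl (1.05 equiv), Et3N (2.2 equiv), CH2Cl2, 0 °C to rt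
Reagents that add atoms: N,O-dimethylhydroxylamine hydrochloride, CNOC.Cl
Why: Weinreb amide formation by N-acylation, in which Et3N frees the hydroxylamine and takes up both equivalents of HCl, and no Lewis acid is present that could decarbonylate the methoxyacetyl unit.

Step 8
Reactants: 14 N,2-dimethoxy-N-methylacetamide
Product: 16 1-methoxybut-3-en-2-one, via magnesium chelate 15 (not isolated)
Conditions: CH2=CHMgBr (1.15 equiv), THF, −78 to 0 °C; cannulated into cold 2 M HCl/Et2O; distilled under reduced pressure over BHT, stored cold and used promptly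
Reagents that add atoms: vinylmagnesium bromide, C=C[Mg]Br
Why: Weinreb ketone synthesis, in which chelate 15 survives until the quench so that no second addition occurs, and the inverse quench into excess cold acid keeps the released hydroxylamine protonated so that it cannot add to the vinyl ketone.

Step 9
Reactants: 12 3-[(3R,4R)-2-oxo-4-(3,4,5-trimethoxybenzyl)tetrahydrofuran-3-yl]propanal; 16 1-methoxybut-3-en-2-one
Product: 19 (3R,4R)-3-[(3-methoxy-4-oxocyclohex-2-en-1-yl)methyl]-4-(3,4,5-trimethoxybenzyl)dihydrofuran-2(3H)-one (both epimers at the side-chain-bearing ring carbon), via keto aldehyde 17 (not isolated), via ring aldol 18 (not isolated)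
Conditions: 16 (1.5 equiv), (S)-2-[methoxy(diphenyl)methyl]pyrrolidine (10 mol %), ethyl 3,4-dihydroxybenzoate (20 mol %), CH2Cl2, 4 °C to rt; volatiles off; then piperidine, AcOH (30 mol % each), toluene, 70 °C
Reagents that add atoms: none
Why: The hindered pyrrolidine turns aldehyde 12 into its (E)-enamine, whose nucleophilic carbon (the aldehyde α-carbon) adds to the CH2 terminus of enone 16, activated by hydrogen bonds from the catechol, and hydrolysis releases 1,5-keto aldehyde 17 (carbocycle bond C4–C5). Piperidinium acetate then enolises the ketone towards its methoxymethyl carbon, which attacks the aldehyde to give aldol 18, and E1cB loss of water leaves the conjugated 2-methoxy enone 19 (carbocycle bond C2=C3). The closest known chemistry is the organocatalytic form of the Stork enamine–Robinson annulation, which makes 4-substituted cyclohexenones from linear aldehydes and vinyl ketones, together with the established use of methoxymethyl vinyl ketone as a Robinson acceptor. The carbocycle closes in the 6-(enolendo)-exo-trig mode; closure from the other ketone α-carbon or from the aldehyde α-carbon would give four-membered rings, and the lactone α-carbon, which could reach the ketone through a six-membered ring, is not enolised by an ammonium acetate buffer. Carbocycle C4 (and the two transient oxygenated carbons of 18) form without control as epimer mixtures, which is accepted because all of them are sp2 after step 10, while lactone C3 and C4 are not touched and already hold the thermodynamically preferred trans arrangement. The step needs cross-Michael addition to win over aldehyde self-aldol and over a second alkylation, which is secured by the bulk of the catalyst, by the excess of the unhindered and highly electrophilic enone, and by the slow enamine formation of the α-branched adduct 17.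

Step 10
Reactants: 19 (3R,4R)-3-[(3-methoxy-4-oxocyclohex-2-en-1-yl)methyl]-4-(3,4,5-trimethoxybenzyl)dihydrofuran-2(3H)-one
Product: 21 (3R,4R)-3-(4-hydroxy-3-methoxybenzyl)-4-(3,4,5-trimethoxybenzyl)dihydrofuran-2(3H)-one (target), via cross-conjugated dienone 20 (not isolated)
Conditions: Pd(O2CCF3)2 (5 mol %), 2-(dimethylamino)pyridine (10 mol %), TsOH·H2O (20 mol %), O2 (1 atm), DMSO, 80 °C
Reagents that add atoms: none
Why: Aerobic palladium-catalysed dehydrogenation of a cyclohexenone to a phenol, in which a divalent palladium enolate at carbocycle C6 undergoes β-hydride elimination to dienone 20, 20 still bears H on the alkylated carbon and tautomerises at once to the guaiacol, O2 returns zerovalent palladium to the divalent state, both epimers of 19 converge, and the lactone stereocentres take no part.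

**Compound list**
1 | 3,4,5-trimethoxybenzaldehyde | COc1cc(C=O)cc(OC)c1OC | starting material
2 | dimethyl succinate | COC(=O)CCC(=O)OC | starting material
3 | methyl 5-oxo-2-(3,4,5-trimethoxyphenyl)tetrahydrofuran-3-carboxylate (paraconic lactone, racemic diastereomer mixture, not isolated) | COC(=O)C1CC(=O)OC1c1cc(OC)c(OC)c(OC)c1 | intermediate
4 | (E)-3-(methoxycarbonyl)-4-(3,4,5-trimethoxyphenyl)but-3-enoic acid | COC(=O)/C(CC(=O)O)=C/c1cc(OC)c(OC)c(OC)c1 | intermediate
5 | (R)-3-(methoxycarbonyl)-4-(3,4,5-trimethoxyphenyl)butanoic acid | COC(=O)[C@@H](CC(=O)O)Cc1cc(OC)c(OC)c(OC)c1 | intermediate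
6 | (R)-3-(hydroxymethyl)-4-(3,4,5-trimethoxyphenyl)butanoic acid (not isolated) | OC[C@@H](CC(=O)O)Cc1cc(OC)c(OC)c(OC)c1 | intermediate
7 | (R)-4-(3,4,5-trimethoxybenzyl)dihydrofuran-2(3H)-one | O=C1OC[C@H](Cc2cc(OC)c(OC)c(OC)c2)C1 | intermediate
8 | lithium (R)-4-(3,4,5-trimethoxybenzyl)-4,5-dihydrofuran-2-olate (not isolated) | [Li+].[O-]C1=C[C@@H](Cc2cc(OC)c(OC)c(OC)c2)CO1 | intermediate
9 | (3R,4R)-3-allyl-4-(3,4,5-trimethoxybenzyl)dihydrofuran-2(3H)-one | C=CC[C@H]1C(=O)OC[C@@H]1Cc1cc(OC)c(OC)c(OC)c1 | intermediate
10 | (3R,4R)-3-[3-(9-borabicyclo[3.3.1]nonan-9-yl)propyl]-4-(3,4,5-trimethoxybenzyl)dihydrofuran-2(3H)-one (not isolated) | C1CC2CCCC(C1)B2CCC[C@H]3C(=O)OC[C@@H]3Cc4cc(OC)c(OC)c(OC)c4 | intermediate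
11 | (3R,4R)-3-(3-hydroxypropyl)-4-(3,4,5-trimethoxybenzyl)dihydrofuran-2(3H)-one | OCCC[C@H]1C(=O)OC[C@@H]1Cc1cc(OC)c(OC)c(OC)c1 | intermediate
12 | 3-[(3R,4R)-2-oxo-4-(3,4,5-trimethoxybenzyl)tetrahydrofuran-3-yl]propanal | O=CCC[C@H]1C(=O)OC[C@@H]1Cc1cc(OC)c(OC)c(OC)c1 | intermediate
13 | methoxyacetyl chloride | COCC(Cl)=O | starting material
14 | N,2-dimethoxy-N-methylacetamide | COCC(=O)N(C)OC | intermediate
15 | bromomagnesium 1-methoxy-2-[methoxy(methyl)amino]but-3-en-2-olate (chelated tetrahedral adduct, not isolated) | COCC(O[Mg]Br)(C=C)N(C)OC | intermediate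
16 | 1-methoxybut-3-en-2-one | COCC(=O)C=C | intermediate
17 | 6-methoxy-5-oxo-2-{[(3R,4R)-2-oxo-4-(3,4,5-trimethoxybenzyl)tetrahydrofuran-3-yl]methyl}hexanal (both C2 epimers, not isolated) | COCC(=O)CCC(C=O)C[C@H]1C(=O)OC[C@@H]1Cc1cc(OC)c(OC)c(OC)c1 | intermediate
18 | (3R,4R)-3-[(2-hydroxy-3-methoxy-4-oxocyclohexyl)methyl]-4-(3,4,5-trimethoxybenzyl)dihydrofuran-2(3H)-one (diastereomer mixture, not isolated) | COC1C(O)C(C[C@H]2C(=O)OC[C@@H]2Cc2cc(OC)c(OC)c(OC)c2)CCC1=O | intermediate
19 | (3R,4R)-3-[(3-methoxy-4-oxocyclohex-2-en-1-yl)methyl]-4-(3,4,5-trimethoxybenzyl)dihydrofuran-2(3H)-one (both epimers at the side-chain-bearing ring carbon) | COC1=CC(C[C@H]2C(=O)OC[C@@H]2Cc2cc(OC)c(OC)c(OC)c2)CCC1=O | intermediate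
20 | (3R,4R)-3-[(3-methoxy-4-oxocyclohexa-2,5-dien-1-yl)methyl]-4-(3,4,5-trimethoxybenzyl)dihydrofuran-2(3H)-one (not isolated) | COC1=CC(C[C@H]2C(=O)OC[C@@H]2Cc2cc(OC)c(OC)c(OC)c2)C=CC1=O | intermediate
21 | (3R,4R)-3-(4-hydroxy-3-methoxybenzyl)-4-(3,4,5-trimethoxybenzyl)dihydrofuran-2(3H)-one | COc1cc(C[C@H]2C(=O)OC[C@@H]2Cc2cc(OC)c(OC)c(OC)c2)ccc1O | target

**Total step count:** 10
**Longest linear sequence:** 8 steps (steps 1–6, 9 and 10). Steps 7 and 8 form the side branch to enone 16.

**Three steps most likely to fail**

Step 9. The catalytic Michael stage may lose out to self-condensation of the aldehyde or to amine-initiated polymerisation of the enone, or the turnover may stall. The fallback keeps the same two bonds but removes free aldehyde and catalysis from the addition.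
- It sets out from 12, which is condensed with pyrrolidine (1.0 equiv, 4 Å sieves, toluene, 0 °C to rt) to the isolated Stork enamine (3R,4R)-3-[(E)-3-(pyrrolidin-1-yl)prop-2-en-1-yl]-4-(3,4,5-trimethoxybenzyl)dihydrofuran-2(3H)-one F1.
- F1 is combined with 16 in toluene at rt, where aldehyde enamines and vinyl ketones join by a formal [4+2] addition. This should give the aminodihydropyran (3R,4R)-3-{[6-(methoxymethyl)-2-(pyrrolidin-1-yl)-3,4-dihydro-2H-pyran-3-yl]methyl}-4-(3,4,5-trimethoxybenzyl)dihydrofuran-2(3H)-one F2.
- Warming F2 in AcOH/NaOAc/H2O opens it to the keto aldehyde, and the liberated pyrrolidinium acetate drives ring closure and dehydration. The route is rejoined at 19.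

Step 10. The catalyst may deposit as zerovalent palladium before conversion is complete. The enol ether may hydrolyse in the acidic wet DMSO, or the electron-rich phenol may be oxidised further. The fallback is metal-free and stepwise.
- It sets out from 19. Soft enolisation (TBSOTf, Et3N, CH2Cl2, −78 to 0 °C) at the α′-CH2 should give the cross-conjugated silyl dienol ether (3R,4R)-3-{[4-(tert-butyldimethylsilyloxy)-3-methoxycyclohexa-2,4-dien-1-yl]methyl}-4-(3,4,5-trimethoxybenzyl)dihydrofuran-2(3H)-one F3.
- F3 is a cyclohexa-1,3-diene that DDQ (1.1 equiv, toluene, rt) aromatises by hydride abstraction and proton loss. The product is the aryl silyl ether (3R,4R)-3-[4-(tert-butyldimethylsilyloxy)-3-methoxybenzyl]-4-(3,4,5-trimethoxybenzyl)dihydrofuran-2(3H)-one F4.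
- Bu4NF/AcOH in THF at 0 °C removes the silyl group, and any partial loss of silicon during the DDQ stage converges here as well. The route is rejoined at 21.

Step 8. The liberated hydroxylamine or excess Grignard reagent may add in conjugate fashion during the quench. The volatile enone may also be lost by polymerisation or evaporation on isolation. The fallback replaces the organomagnesium addition by a Stille acylation.
- It sets out from 13, which is coupled with Bu3SnCH=CH2 (1.0 equiv) under PdCl2(PPh3)2 (1 mol %) in THF at 50 °C with a trace of BHT.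
- No amine or hard nucleophile is present, and the enone is distilled straight out of the pot away from the tin residue. The route is rejoined at 16. This fallback makes no compound outside the list (F0).

**Further compounds**
F1 | step 9 | (3R,4R)-3-[(E)-3-(pyrrolidin-1-yl)prop-2-en-1-yl]-4-(3,4,5-trimethoxybenzyl)dihydrofuran-2(3H)-one | C1CCN(C1)/C=C/C[C@H]2C(=O)OC[C@@H]2Cc3cc(OC)c(OC)c(OC)c3
F2 | step 9 | (3R,4R)-3-{[6-(methoxymethyl)-2-(pyrrolidin-1-yl)-3,4-dihydro-2H-pyran-3-yl]methyl}-4-(3,4,5-trimethoxybenzyl)dihydrofuran-2(3H)-one (diastereomer mixture) | COCC1=CCC(C[C@H]2C(=O)OC[C@@H]2Cc3cc(OC)c(OC)c(OC)c3)C(O1)N4CCCC4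
F3 | step 10 | (3R,4R)-3-{[4-(tert-butyldimethylsilyloxy)-3-methoxycyclohexa-2,4-dien-1-yl]methyl}-4-(3,4,5-trimethoxybenzyl)dihydrofuran-2(3H)-one (both ring epimers) | COC1=CC(C[C@H]2C(=O)OC[C@@H]2Cc3cc(OC)c(OC)c(OC)c3)CC=C1O[Si](C)(C)C(C)(C)C
F4 | step 10 | (3R,4R)-3-[4-(tert-butyldimethylsilyloxy)-3-methoxybenzyl]-4-(3,4,5-trimethoxybenzyl)dihydrofuran-2(3H)-one | COc1cc(C[C@H]2C(=O)OC[C@@H]2Cc3cc(OC)c(OC)c(OC)c3)ccc1O[Si](C)(C)C(C)(C)C
F0 | step 8 | none | none
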